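**Plan**

- Numbering used in the discussion: lactone O1, C2(=O), C3(Me), C4(OH), C5, exocyclic C6, stereocentre C7, chain C8–C18 (C11 carries the methylidene, C14=C15 is the trisubstituted alkene, C18 is the furyl ketone carbon). The retrosynthesis cuts O1–C5 first, then C3–C4 (propionate dianion aldol), C4–C5 and C5–C6 (two one-carbon homologations of a C6 aldehyde), C8–C9 (sp3–sp3 coupling) and C16–C17 (enolate allylation).
- Enabling feature: in the furanone ring, O1 is bonded to C5, an sp2 carbon of the exocyclic C5=C6 alkene. The O1–C5 bond can therefore be made by C–O coupling of the C2 carboxylate with a C5 vinyl iodide whose geometry (chain cis to C4) is fixed beforehand.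
- Forward order: myrcene is oxidised at C16, joined to 3-acetylfuran and ketalised; its diene end is hydroborated and coupled at C8–C9 with the Grignard reagent of the C7 building block. The aldehyde is then taken to ynoate, vinyl iodide, iodoenal and aldol adduct; the lactone is the only ring formed (the furan is purchased), followed by oxidation and deketalisation.
- Stereochemistry: C7 comes unchanged from (R)-3-bromo-2-methylpropan-1-ol (the descriptor becomes S only through priority changes). The 14E alkene comes from E-selective SeO2 oxidation of myrcene. The 5E alkene comes from syn-hydrostannation of the ynoate and two retentive exchanges at C5 (Sn to I to O). C3 and C4 are left undefined and vanish on oxidation.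

Key step: step 17

Assumption: the target is treated as the 4-hydroxy enol tautomer shown in its SMILES. Systematic names below carry their own locants, while the discussion uses the ring numbering given above.

**Route**

Step 1
Reactants: 1 myrcene
Product: 2 (2E)-2-methyl-6-methylideneocta-2,7-dien-1-ol
Conditions: SeO2 (cat.), t-BuOOH, salicylic acid (cat.), CH2Cl2, rt
Reagents that add atoms: selenium dioxide, O=[Se]=O (oxygen carrier, catalytic); tert-butyl hydroperoxide, CC(C)(C)OO (terminal oxygen source)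
Why: Riley allylic oxidation (ene reaction of SeO2 followed by a [2,3]-sigmatropic shift) attacks the more electron-rich trisubstituted alkene at its E-methyl group, so the primary (E)-allylic alcohol should form with the conjugated diene untouched, which fixes the geometry of the C14=C15 alkene.

Step 2
Reactants: 2 (2E)-2-methyl-6-methylideneocta-2,7-dien-1-ol
Product: 3 (2E)-1-bromo-2-methyl-6-methylideneocta-2,7-diene
Conditions: CBr4, PPh3, CH2Cl2, 0 °C
Reagents that add atoms: carbon tetrabromide, BrC(Br)(Br)Br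
Why: Appel bromination activates the primary allylic alcohol as an oxyphosphonium ion that bromide displaces under neutral conditions without allylic transposition or change of alkene geometry.

Step 3
Reactants: 3 (2E)-1-bromo-2-methyl-6-methylideneocta-2,7-diene; 4 3-acetylfuran
Product: 6 (4E)-1-(furan-3-yl)-4-methyl-8-methylidenedeca-4,9-dien-1-one, via lithium enolate of 3-acetylfuran 5 (not isolated)
Conditions: 4 (excess), LiN(i-Pr)2, THF, −78 °C; then 3, DMPU, −78 to 0 °C
Reagents that add atoms: none
Why: Alkylation of a kinetic lithium enolate: the methyl ketone is deprotonated irreversibly at low temperature and the enolate, kept in excess to limit dialkylation, displaces the primary allylic bromide in an SN2 reaction that forms the C16–C17 bond.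

Step 4
Reactants: 6 (4E)-1-(furan-3-yl)-4-methyl-8-methylidenedeca-4,9-dien-1-one
Product: 7 2-(furan-3-yl)-2-[(3E)-3-methyl-7-methylidenenona-3,8-dien-1-yl]-1,3-dioxolane
Conditions: Me3SiOCH2CH2OSiMe3, Me3SiOTf (cat.), CH2Cl2, −78 to −20 °C; pyridine quench
Reagents that add atoms: 1,2-bis(trimethylsilyloxy)ethane, C[Si](C)(C)OCCO[Si](C)(C)C
Why: Trimethylsilyl triflate-catalysed ketalisation with the bis-silyl ether of ethylene glycol is driven by formation of hexamethyldisiloxane and runs aprotic and cold, conditions the diene and the furan should tolerate.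

Step 5
Reactants: 7 2-(furan-3-yl)-2-[(3E)-3-methyl-7-methylidenenona-3,8-dien-1-yl]-1,3-dioxolane
Product: 9 (6E)-9-[2-(furan-3-yl)-1,3-dioxolan-2-yl]-7-methyl-3-methylidenenon-6-en-1-ol, via homoallyl(disiamyl)borane 8 (not isolated)
Conditions: disiamylborane (from BH3·THF and 2-methylbut-2-ene), THF, 0 °C; then NaOH, H2O2, 0 °C to rt
Reagents that add atoms: hydrogen peroxide, OO
Why: Hydroboration–oxidation with a bulky dialkylborane places boron anti-Markovnikov on the unsubstituted terminus of the 2-substituted 1,3-diene, much faster than on the trisubstituted alkene or the furan, and alkaline peroxide then replaces boron by hydroxyl with the 1,1-disubstituted alkene left in place.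

Step 6
Reactants: 9 (6E)-9-[2-(furan-3-yl)-1,3-dioxolan-2-yl]-7-methyl-3-methylidenenon-6-en-1-ol
Product: 10 (6E)-9-[2-(furan-3-yl)-1,3-dioxolan-2-yl]-7-methyl-3-methylidenenon-6-en-1-yl 4-methylbenzenesulfonate
Conditions: TsCl, Et3N, DMAP (cat.), CH2Cl2, 0 °C
Reagents that add atoms: 4-methylbenzenesulfonyl chloride, Cc1ccc(cc1)S(=O)(=O)Cl
Why: Sulfonylation of the unhindered primary alcohol under basic conditions gives the leaving group needed for the sp3–sp3 coupling.

Step 7
Reactants: 11 (R)-3-bromo-2-methylpropan-1-ol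
Product: 12 (R)-(3-bromo-2-methylpropoxy)(tert-butyl)dimethylsilane
Conditions: TBSCl, imidazole, CH2Cl2, 0 °C to rt
Reagents that add atoms: tert-butyldimethylsilyl chloride, CC(C)(C)[Si](C)(C)Cl
Why: Silyl ether formation masks the hydroxyl so that the bromide can be converted into a Grignard reagent, and no bond to the stereocentre is touched.

Step 8
Reactants: 10 (6E)-9-[2-(furan-3-yl)-1,3-dioxolan-2-yl]-7-methyl-3-methylidenenon-6-en-1-yl 4-methylbenzenesulfonate; 12 (R)-(3-bromo-2-methylpropoxy)(tert-butyl)dimethylsilane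
Product: 14 tert-butyl{[(2S,9E)-12-[2-(furan-3-yl)-1,3-dioxolan-2-yl]-2,10-dimethyl-6-methylidenedodec-9-en-1-yl]oxy}dimethylsilane, via silyloxypropylmagnesium bromide 13 (not isolated)
Conditions: 12, Mg, THF, 40 °C; then 10, Li2CuCl4 (cat.), THF, −78 °C to rt
Reagents that add atoms: none
Why: Copper-catalysed Grignard cross-coupling with a primary alkyl tosylate (Kochi-type) forms the C8–C9 bond through a transient alkylcuprate, and the stereocentre, one carbon removed from magnesium, is not involved, so the (R)-bromide should deliver the (2S)-configured chain.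

Step 9
Reactants: 14 tert-butyl{[(2S,9E)-12-[2-(furan-3-yl)-1,3-dioxolan-2-yl]-2,10-dimethyl-6-methylidenedodec-9-en-1-yl]oxy}dimethylsilane
Product: 15 (2S,9E)-12-[2-(furan-3-yl)-1,3-dioxolan-2-yl]-2,10-dimethyl-6-methylidenedodec-9-en-1-ol
Conditions: Bu4NF, THF, 0 °C to rt
Reagents that add atoms: none
Why: Fluoride-mediated desilylation is driven by the strong Si–F bond and leaves the dioxolane, the furan and the alkenes alone.

Step 10
Reactants: 15 (2S,9E)-12-[2-(furan-3-yl)-1,3-dioxolan-2-yl]-2,10-dimethyl-6-methylidenedodec-9-en-1-ol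
Product: 16 (2S,9E)-12-[2-(furan-3-yl)-1,3-dioxolan-2-yl]-2,10-dimethyl-6-methylidenedodec-9-enal
Conditions: Dess–Martin periodinane, NaHCO3, CH2Cl2, 0 °C to rt; used at once
Reagents that add atoms: none
Why: Dess–Martin oxidation under bicarbonate buffering stops at the aldehyde and is mild enough not to epimerise the α-methyl stereocentre or open the ketal.

Step 11
Reactants: 16 (2S,9E)-12-[2-(furan-3-yl)-1,3-dioxolan-2-yl]-2,10-dimethyl-6-methylidenedodec-9-enal
Product: 17 2-[(3E,11S)-13,13-dibromo-3,11-dimethyl-7-methylidenetrideca-3,12-dien-1-yl]-2-(furan-3-yl)-1,3-dioxolane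
Conditions: CBr4, PPh3, Et3N, CH2Cl2, 0 °C
Reagents that add atoms: carbon tetrabromide, BrC(Br)(Br)Br
Why: Corey–Fuchs dibromo-olefination (Wittig reaction of the dibromomethylene ylide) adds the future C5 carbon, and the amine buffer keeps the medium non-acidic so that the ketal and the α-stereocentre survive.

Step 12
Reactants: 17 2-[(3E,11S)-13,13-dibromo-3,11-dimethyl-7-methylidenetrideca-3,12-dien-1-yl]-2-(furan-3-yl)-1,3-dioxolane
Product: 19 methyl (4S,11E)-14-[2-(furan-3-yl)-1,3-dioxolan-2-yl]-4,12-dimethyl-8-methylidenetetradec-11-en-2-ynoate, via lithium acetylide 18 (not isolated)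
Conditions: n-BuLi (2 equiv), THF, −78 °C; then ClCO2Me, −78 to 0 °C
Reagents that add atoms: methyl chloroformate, COC(=O)Cl
Why: Second stage of the Corey–Fuchs sequence: bromine–lithium exchange and Fritsch–Buttenberg–Wiechell-type elimination give the lithium acetylide, which is acylated in the same flask by methyl chloroformate to the ynoate that carries C4.

Step 13
Reactants: 19 methyl (4S,11E)-14-[2-(furan-3-yl)-1,3-dioxolan-2-yl]-4,12-dimethyl-8-methylidenetetradec-11-en-2-ynoate
Product: 21 methyl (2E,4S,11E)-14-[2-(furan-3-yl)-1,3-dioxolan-2-yl]-2-iodo-4,12-dimethyl-8-methylidenetetradeca-2,11-dienoate, via alpha-stannyl enoate 20 (not isolated)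
Conditions: Bu3SnH, Pd(PPh3)4 (cat.), THF, 0 °C to rt; then I2 (titrated to faint colour), CH2Cl2, 0 °C, dark
Reagents that add atoms: iodine, II
Why: Palladium-catalysed hydrostannation of a 2-alkynoate adds hydrogen and tin syn with tin at the α-carbon (C5), which places the chain cis to the ester carbon C4, and iododestannylation then replaces tin by iodine with retention.

Step 14
Reactants: 21 methyl (2E,4S,11E)-14-[2-(furan-3-yl)-1,3-dioxolan-2-yl]-2-iodo-4,12-dimethyl-8-methylidenetetradeca-2,11-dienoate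
Product: 22 (2E,4S,11E)-14-[2-(furan-3-yl)-1,3-dioxolan-2-yl]-2-iodo-4,12-dimethyl-8-methylidenetetradeca-2,11-dien-1-ol
Conditions: i-Bu2AlH, CH2Cl2, −78 °C; aqueous potassium sodium tartrate
Reagents that add atoms: none
Why: 1,2-Reduction of the ester with i-Bu2AlH at low temperature gives the allylic alcohol without touching the vinyl iodide, the ketal or the alkene geometry.

Step 15
Reactants: 22 (2E,4S,11E)-14-[2-(furan-3-yl)-1,3-dioxolan-2-yl]-2-iodo-4,12-dimethyl-8-methylidenetetradeca-2,11-dien-1-ol
Product: 23 (2E,4S,11E)-14-[2-(furan-3-yl)-1,3-dioxolan-2-yl]-2-iodo-4,12-dimethyl-8-methylidenetetradeca-2,11-dienal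
Conditions: MnO2, CH2Cl2, rt, dark; used at once
Reagents that add atoms: none
Why: Allylic oxidation with MnO2 is neutral and selective for the allylic alcohol, which should give the α-iodoenal without isomerising the C5=C6 bond.

Step 16
Reactants: 23 (2E,4S,11E)-14-[2-(furan-3-yl)-1,3-dioxolan-2-yl]-2-iodo-4,12-dimethyl-8-methylidenetetradeca-2,11-dienal; 24 propionic acid
Product: 26 (4E,6S,13E)-16-[2-(furan-3-yl)-1,3-dioxolan-2-yl]-3-hydroxy-4-iodo-2,6,14-trimethyl-10-methylidenehexadeca-4,13-dienoic acid (diastereomer mixture at ring C3 and C4), via dilithium propionate enediolate 25 (not isolated)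
Conditions: 24, LiN(i-Pr)2 (2 equiv), THF, 0 °C; then 23, −78 °C; cold dilute HCl to pH 4
Reagents that add atoms: none
Why: Aldol addition of a carboxylic acid dianion (Ivanov-type): the dilithium enediolate adds 1,2 to the electron-poor enal at low temperature and gives the β-hydroxy acid directly, and the two new stereocentres (C3, C4) are formed without control on purpose because both become sp2 in step 18.

Step 17
Reactants: 26 (4E,6S,13E)-16-[2-(furan-3-yl)-1,3-dioxolan-2-yl]-3-hydroxy-4-iodo-2,6,14-trimethyl-10-methylidenehexadeca-4,13-dienoic acid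
Product: 28 (5E)-5-[(2S,9E)-12-[2-(furan-3-yl)-1,3-dioxolan-2-yl]-2,10-dimethyl-6-methylidenedodec-9-en-1-ylidene]-4-hydroxy-3-methyloxolan-2-one (diastereomer mixture at ring C3 and C4), via caesium carboxylate 27 (not isolated)
Conditions: CuI (cat.), trans-N,N'-dimethylcyclohexane-1,2-diamine (cat.), Cs2CO3, THF, 50 °C, degassed, dark
Reagents that add atoms: none
Why: Cs2CO3 turns the acid into the caesium carboxylate 27, which binds the diamine-ligated monovalent copper; the copper carboxylate then activates the C5–I bond (oxidative addition to a trivalent copper alkenyl species) and C–O reductive elimination forms O1–C5 at the carbon that carried iodine. The closest known reaction type is the Ullmann-type copper-catalysed intramolecular O-vinylation of 4-halo-4-enoic acids to γ-alkylidene butyrolactones, of which 26 is a more substituted member. The one ring formed is the five-membered lactone, closed in the 5-exo-trig mode by the carboxylate oxygen on sp2 C5, with C5=C6 left exocyclic. No stereocentre is created; the stereochemical element is the C5=C6 geometry, which is retained because the alkenyl–copper intermediate does not rotate, so the chain stays cis to C4 (E). The step needs chemoselection of the carboxylate over the C4 hydroxyl and survival of that hydroxyl: the hydroxyl could only close a three-membered ring, the mild carbonate base at moderate temperature should not trigger β-elimination, and the mixed C3/C4 configurations do not matter because every diastereomer converges in step 18.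

Step 18
Reactants: 28 (5E)-5-[(2S,9E)-12-[2-(furan-3-yl)-1,3-dioxolan-2-yl]-2,10-dimethyl-6-methylidenedodec-9-en-1-ylidene]-4-hydroxy-3-methyloxolan-2-one
Product: 29 (5E)-5-[(2S,9E)-12-[2-(furan-3-yl)-1,3-dioxolan-2-yl]-2,10-dimethyl-6-methylidenedodec-9-en-1-ylidene]-4-hydroxy-3-methylfuran-2(5H)-one
Conditions: Dess–Martin periodinane, CH2Cl2, 0 °C to rt; pH 4 buffer wash
Reagents that add atoms: none
Why: Dess–Martin oxidation of the secondary alcohol gives the β-keto lactone, which enolises to the tetronic acid and thereby erases the C3 and C4 stereocentres.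

Step 19
Reactants: 29 (5E)-5-[(2S,9E)-12-[2-(furan-3-yl)-1,3-dioxolan-2-yl]-2,10-dimethyl-6-methylidenedodec-9-en-1-ylidene]-4-hydroxy-3-methylfuran-2(5H)-one
Product: 30 (5E)-5-[(2S,9E)-13-(furan-3-yl)-2,10-dimethyl-6-methylidene-13-oxotridec-9-en-1-ylidene]-4-hydroxy-3-methylfuran-2(5H)-one (CNP0018618.1)
Conditions: HCl (0.5 M aq.), THF, 0 °C to rt, dark
Reagents that add atoms: water, O
Why: Acid-catalysed hydrolysis of the dioxolane, helped by the furyl group that stabilises the oxocarbenium ion, releases the aryl ketone under conditions mild enough for the enol lactone, the furan and the exocyclic alkene.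

**Compound list**

1 | myrcene (7-methyl-3-methylideneocta-1,6-diene) | C=CC(=C)CCC=C(C)C | starting material
2 | (2E)-2-methyl-6-methylideneocta-2,7-dien-1-ol | C=CC(=C)CC/C=C(\C)CO | intermediate
3 | (2E)-1-bromo-2-methyl-6-methylideneocta-2,7-diene | C=CC(=C)CC/C=C(\C)CBr | intermediate
4 | 3-acetylfuran (1-(furan-3-yl)ethan-1-one) | CC(=O)c1ccoc1 | starting material
5 | lithium 1-(furan-3-yl)ethen-1-olate (lithium enolate of 4) | C=C(O[Li])c1ccoc1 | intermediate
6 | (4E)-1-(furan-3-yl)-4-methyl-8-methylidenedeca-4,9-dien-1-one | C=CC(=C)CC/C=C(\C)CCC(=O)c1ccoc1 | intermediate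
7 | 2-(furan-3-yl)-2-[(3E)-3-methyl-7-methylidenenona-3,8-dien-1-yl]-1,3-dioxolane | C=CC(=C)CC/C=C(\C)CCC1(OCCO1)c1ccoc1 | intermediate
8 | [(6E)-9-[2-(furan-3-yl)-1,3-dioxolan-2-yl]-7-methyl-3-methylidenenon-6-en-1-yl]bis(3-methylbutan-2-yl)borane | CC(C)C(C)B(C(C)C(C)C)CCC(=C)CC/C=C(\C)CCC1(OCCO1)c1ccoc1 | intermediate
9 | (6E)-9-[2-(furan-3-yl)-1,3-dioxolan-2-yl]-7-methyl-3-methylidenenon-6-en-1-ol | OCCC(=C)CC/C=C(\C)CCC1(OCCO1)c1ccoc1 | intermediate
10 | (6E)-9-[2-(furan-3-yl)-1,3-dioxolan-2-yl]-7-methyl-3-methylidenenon-6-en-1-yl 4-methylbenzenesulfonate | Cc1ccc(cc1)S(=O)(=O)OCCC(=C)CC/C=C(\C)CCC1(OCCO1)c1ccoc1 | intermediate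
11 | (R)-3-bromo-2-methylpropan-1-ol | BrC[C@H](C)CO | starting material
12 | (R)-(3-bromo-2-methylpropoxy)(tert-butyl)dimethylsilane | BrC[C@H](C)CO[Si](C)(C)C(C)(C)C | intermediate
13 | [(2R)-3-{[tert-butyl(dimethyl)silyl]oxy}-2-methylpropyl]magnesium bromide | Br[Mg]C[C@H](C)CO[Si](C)(C)C(C)(C)C | intermediate
14 | tert-butyl{[(2S,9E)-12-[2-(furan-3-yl)-1,3-dioxolan-2-yl]-2,10-dimethyl-6-methylidenedodec-9-en-1-yl]oxy}dimethylsilane | C=C(CC/C=C(\C)CCC1(OCCO1)c1ccoc1)CCC[C@H](C)CO[Si](C)(C)C(C)(C)C | intermediate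
15 | (2S,9E)-12-[2-(furan-3-yl)-1,3-dioxolan-2-yl]-2,10-dimethyl-6-methylidenedodec-9-en-1-ol | C=C(CC/C=C(\C)CCC1(OCCO1)c1ccoc1)CCC[C@H](C)CO | intermediate
16 | (2S,9E)-12-[2-(furan-3-yl)-1,3-dioxolan-2-yl]-2,10-dimethyl-6-methylidenedodec-9-enal | C=C(CC/C=C(\C)CCC1(OCCO1)c1ccoc1)CCC[C@H](C)C=O | intermediate
17 | 2-[(3E,11S)-13,13-dibromo-3,11-dimethyl-7-methylidenetrideca-3,12-dien-1-yl]-2-(furan-3-yl)-1,3-dioxolane | C=C(CC/C=C(\C)CCC1(OCCO1)c1ccoc1)CCC[C@H](C)C=C(Br)Br | intermediate
18 | lithium (3S,10E)-13-[2-(furan-3-yl)-1,3-dioxolan-2-yl]-3,11-dimethyl-7-methylidenetridec-10-en-1-yn-1-ide | C=C(CC/C=C(\C)CCC1(OCCO1)c1ccoc1)CCC[C@H](C)C#C[Li] | intermediate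
19 | methyl (4S,11E)-14-[2-(furan-3-yl)-1,3-dioxolan-2-yl]-4,12-dimethyl-8-methylidenetetradec-11-en-2-ynoate | C=C(CC/C=C(\C)CCC1(OCCO1)c1ccoc1)CCC[C@H](C)C#CC(=O)OC | intermediate
20 | methyl (2E,4S,11E)-14-[2-(furan-3-yl)-1,3-dioxolan-2-yl]-4,12-dimethyl-8-methylidene-2-(tributylstannyl)tetradeca-2,11-dienoate | C=C(CC/C=C(\C)CCC1(OCCO1)c1ccoc1)CCC[C@H](C)/C=C(/[Sn](CCCC)(CCCC)CCCC)C(=O)OC | intermediate
21 | methyl (2E,4S,11E)-14-[2-(furan-3-yl)-1,3-dioxolan-2-yl]-2-iodo-4,12-dimethyl-8-methylidenetetradeca-2,11-dienoate | C=C(CC/C=C(\C)CCC1(OCCO1)c1ccoc1)CCC[C@H](C)/C=C(/I)C(=O)OC | intermediate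
22 | (2E,4S,11E)-14-[2-(furan-3-yl)-1,3-dioxolan-2-yl]-2-iodo-4,12-dimethyl-8-methylidenetetradeca-2,11-dien-1-ol | C=C(CC/C=C(\C)CCC1(OCCO1)c1ccoc1)CCC[C@H](C)/C=C(/I)CO | intermediate
23 | (2E,4S,11E)-14-[2-(furan-3-yl)-1,3-dioxolan-2-yl]-2-iodo-4,12-dimethyl-8-methylidenetetradeca-2,11-dienal | C=C(CC/C=C(\C)CCC1(OCCO1)c1ccoc1)CCC[C@H](C)/C=C(/I)C=O | intermediate
24 | propionic acid | CCC(=O)O | starting material
25 | dilithium prop-1-ene-1,1-bis(olate) (dianion of 24) | CC=C(O[Li])O[Li] | intermediate
26 | (4E,6S,13E)-16-[2-(furan-3-yl)-1,3-dioxolan-2-yl]-3-hydroxy-4-iodo-2,6,14-trimethyl-10-methylidenehexadeca-4,13-dienoic acid (diastereomer mixture at chain C2 and C3, which are ring C3 and C4) | C=C(CC/C=C(\C)CCC1(OCCO1)c1ccoc1)CCC[C@H](C)/C=C(/I)C(O)C(C)C(=O)O | intermediate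
27 | caesium salt of acid 26 | C=C(CC/C=C(\C)CCC1(OCCO1)c1ccoc1)CCC[C@H](C)/C=C(/I)C(O)C(C)C(=O)[O-].[Cs+] | intermediate
28 | (5E)-5-[(2S,9E)-12-[2-(furan-3-yl)-1,3-dioxolan-2-yl]-2,10-dimethyl-6-methylidenedodec-9-en-1-ylidene]-4-hydroxy-3-methyloxolan-2-one (diastereomer mixture at ring C3 and C4) | C=C(CC/C=C(\C)CCC1(OCCO1)c1ccoc1)CCC[C@H](C)/C=C1/OC(=O)C(C)C1O | intermediate
29 | (5E)-5-[(2S,9E)-12-[2-(furan-3-yl)-1,3-dioxolan-2-yl]-2,10-dimethyl-6-methylidenedodec-9-en-1-ylidene]-4-hydroxy-3-methylfuran-2(5H)-one | C=C(CC/C=C(\C)CCC1(OCCO1)c1ccoc1)CCC[C@H](C)/C=C1/OC(=O)C(C)=C1O | intermediate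
30 | (5E)-5-[(2S,9E)-13-(furan-3-yl)-2,10-dimethyl-6-methylidene-13-oxotridec-9-en-1-ylidene]-4-hydroxy-3-methylfuran-2(5H)-one (CNP0018618.1) | C=C(CC/C=C(\C)CCC(=O)c1ccoc1)CCC[C@H](C)/C=C1/OC(=O)C(C)=C1O | target

**Step count and risks**

Total step count: 19. Longest linear sequence: 18 steps (steps 1–6 and 8–19, from myrcene); step 7 is the only branch step.

Steps most likely to fail:

Step 17. The β-hydroxy carboxylate may chelate and sequester copper so that the catalyst stalls, or the free C4 hydroxyl may be lost by base-induced β-elimination once the lactone has formed. The fallback sets out from 26 and masks the hydroxyl before the closure. TBSCl and imidazole in DMF silylate both the hydroxyl and the carboxyl to the bis-silyl derivative F1. K2CO3 in aqueous methanol–THF then cleaves only the silyl ester and gives the O-silyl acid F2. The CuI/diamine/Cs2CO3 closure is run on its caesium carboxylate F3 and should give the silyl-protected enol lactone F4. HF·pyridine buffered with pyridine in THF removes the silyl group and returns to the route at 28.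

Step 16. The strongly basic dianion and the amine it is made with may deprotonate the γ-position (C7–H) of the iodoenal or add reversibly in conjugate fashion, which would erode C7 and the C5=C6 geometry before 1,2-addition takes place. The fallback sets out from 23 and uses a Reformatsky reaction under essentially neutral conditions. Methyl 2-bromopropanoate and zinc dust in THF form the bromozinc ester enolate F5, which adds to 23 at 0 °C to give the β-hydroxy methyl ester F6. LiOH in THF–water at 0 °C, followed by acidification to pH 4, saponifies the ester and returns to the route at 26.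

Step 8. E2 elimination of the homoallylic tosylate by the Grignard reagent (which would regenerate a conjugated diene) or Wurtz-type homocoupling may outrun the copper-catalysed substitution. The fallback sets out from 12 and joins the fragments by sulfone alkylation. PhSO2Na in DMF converts 12 into the sulfone F7. n-BuLi in THF–DMPU at −78 °C gives the α-sulfonyl carbanion F8, a soft and weakly basic nucleophile that should alkylate tosylate 10 to the chain-extended sulfone F9. Reductive desulfonylation with sodium amalgam (Na/Hg) and Na2HPO4 in methanol at −20 °C removes the sulfonyl group and returns to the route at 14.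

Further compounds
F1 | step 17 | tert-butyldimethylsilyl (4E,6S,13E)-3-[(tert-butyldimethylsilyl)oxy]-16-[2-(furan-3-yl)-1,3-dioxolan-2-yl]-4-iodo-2,6,14-trimethyl-10-methylidenehexadeca-4,13-dienoate | C=C(CC/C=C(\C)CCC1(OCCO1)c1ccoc1)CCC[C@H](C)/C=C(/I)C(O[Si](C)(C)C(C)(C)C)C(C)C(=O)O[Si](C)(C)C(C)(C)C
F2 | step 17 | (4E,6S,13E)-3-[(tert-butyldimethylsilyl)oxy]-16-[2-(furan-3-yl)-1,3-dioxolan-2-yl]-4-iodo-2,6,14-trimethyl-10-methylidenehexadeca-4,13-dienoic acid | C=C(CC/C=C(\C)CCC1(OCCO1)c1ccoc1)CCC[C@H](C)/C=C(/I)C(O[Si](C)(C)C(C)(C)C)C(C)C(=O)O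
F3 | step 17 | caesium salt of acid F2 | C=C(CC/C=C(\C)CCC1(OCCO1)c1ccoc1)CCC[C@H](C)/C=C(/I)C(O[Si](C)(C)C(C)(C)C)C(C)C(=O)[O-].[Cs+]
F4 | step 17 | (5E)-4-[(tert-butyldimethylsilyl)oxy]-5-[(2S,9E)-12-[2-(furan-3-yl)-1,3-dioxolan-2-yl]-2,10-dimethyl-6-methylidenedodec-9-en-1-ylidene]-3-methyloxolan-2-one | C=C(CC/C=C(\C)CCC1(OCCO1)c1ccoc1)CCC[C@H](C)/C=C1/OC(=O)C(C)C1O[Si](C)(C)C(C)(C)C
F5 | step 16 | bromo(1-methoxy-1-oxopropan-2-yl)zinc (Reformatsky reagent) | CC([Zn]Br)C(=O)OC
F6 | step 16 | methyl (4E,6S,13E)-16-[2-(furan-3-yl)-1,3-dioxolan-2-yl]-3-hydroxy-4-iodo-2,6,14-trimethyl-10-methylidenehexadeca-4,13-dienoate | C=C(CC/C=C(\C)CCC1(OCCO1)c1ccoc1)CCC[C@H](C)/C=C(/I)C(O)C(C)C(=O)OC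
F7 | step 8 | (R)-tert-butyldimethyl[2-methyl-3-(phenylsulfonyl)propoxy]silane | O=S(=O)(c1ccccc1)C[C@H](C)CO[Si](C)(C)C(C)(C)C
F8 | step 8 | alpha-lithio derivative of sulfone F7 | [Li]C([C@H](C)CO[Si](C)(C)C(C)(C)C)S(=O)(=O)c1ccccc1
F9 | step 8 | tert-butyl{[(2R,9E)-12-[2-(furan-3-yl)-1,3-dioxolan-2-yl]-2,10-dimethyl-6-methylidene-3-(phenylsulfonyl)dodec-9-en-1-yl]oxy}dimethylsilane (epimers at the sulfonyl carbon) | C=C(CC/C=C(\C)CCC1(OCCO1)c1ccoc1)CCC([C@H](C)CO[Si](C)(C)C(C)(C)C)S(=O)(=O)c1ccccc1
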